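The cyclopentane ring of the hydroazulene is opened at C1–C2 and C3–C3a (azulene numbering). This leaves a cycloheptenone whose C4 ketone is flanked by a cyclopropane made of C3a, C8a and C1, and a two-carbon partner, the silyl enol ether of 3-methylbutan-2-one, that carries C2 and the C3 carbinol with its isopropyl group. The key step exploits that C3a is alpha to the C4 oxygen and C1 hangs on the quaternary C8a: a samarium ketyl opens the three-membered ring to a C1 radical and a C3a enolate, which take up the enol ether in a formal [3+2] annulation that builds the cis-fused cyclopentanol in one operation.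

Key step: step 8

Remark: the SMILES is read as a cis-fused hydroazulene with 8a-CH3, H-3a, 3-OH and the C8 acyloxy group on one face and the isopropyl and C4 aroyloxy groups on the other; compounds 12–17 and the text on step 8 (also for the atoms of 9) use the azulene numbers of the target, earlier bicyclic compounds their own numbers; 2, 15 and 3-methylbutanoic anhydride are taken as purchasable.

Step 1
Reactants: 1 2,5-dimethylfuran; 2 1,1,3,3-tetrabromoacetone
Product: 4 (1R,5S)-1,5-dimethyl-8-oxabicyclo[3.2.1]oct-6-en-3-one, via dibromo cycloadduct 3 (not isolated)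
Conditions: Zn, B(OEt)3, THF, rt; then Zn–Cu couple, NH4Cl, MeOH, rt
Reagents that add atoms: none
Why: Zinc reduction of 2 gives the dibromo oxyallyl cation, which adds across C2 and C5 of the furan in a [4+3] cycloaddition; the zinc–copper couple then removes both bromines, and the bridged product is meso.

Step 2
Reactants: 4 (1R,5S)-1,5-dimethyl-8-oxabicyclo[3.2.1]oct-6-en-3-one
Product: 5 3,6-dimethylcyclohepta-2,4,6-trien-1-one (3,6-dimethyltropone)
Conditions: TMSOTf (2.2 equiv), Et3N, CH2Cl2, 0 °C to rt; aq. NaHCO3
Reagents that add atoms: none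
Why: Silyl enol ether formation and two successive β-eliminations of the bridging oxygen (first from one tertiary bridgehead, then as silanolate from the other) aromatise the ring, the known passage from 8-oxabicyclo[3.2.1]oct-6-en-3-ones to tropones.

Step 3
Reactants: 5 3,6-dimethyltropone
Product: 6 rac-(1S,7S)-4,7-dimethylbicyclo[5.1.0]octa-3,5-dien-2-one
Conditions: Me3S(O)I (1.05 equiv), NaH, DMSO, rt
Reagents that add atoms: trimethylsulfoxonium iodide, C[S+](C)(C)=O.[I-]
Why: Corey–Chaykovsky cyclopropanation, in which the sulfoxonium methylide adds to C2 of the tropone and the dienolate closes onto the methyl-bearing C3 as it does with tropone itself; the two enone halves are equivalent, one equivalent of ylide limits double addition, and the necessarily cis-fused product is racemic.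

Step 4
Reactants: 6 rac-4,7-dimethylbicyclo[5.1.0]octa-3,5-dien-2-one
Product: 7 rac-(1S,5R,6S,7R)-5,6-epoxy-4,7-dimethylbicyclo[5.1.0]oct-3-en-2-one (epoxide oxygen anti to the cyclopropane CH2)
Conditions: DMDO, acetone, 0 °C
Reagents that add atoms: dimethyldioxirane, CC1(C)OO1
Why: Electrophilic epoxidation should take the distal, more electron-rich C5–C6 double bond of the dienone (a vinylcyclopropane) from the face opposite the cyclopropane methylene, which places the oxygen cis to the angular methyl group.

Step 5
Reactants: 7 rac-5,6-epoxy-4,7-dimethylbicyclo[5.1.0]oct-3-en-2-one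
Product: 8 rac-(1S,6R,7R)-6-hydroxy-4,7-dimethylbicyclo[5.1.0]oct-4-en-2-one
Conditions: SmI2 (2.2 equiv), THF–MeOH, −90 °C; pH 7 buffer
Reagents that add atoms: none
Why: SmI2 reduction of a γ,δ-epoxy enone opens the allylic C–O bond to a samarium dienolate that methanol protonates at the α-carbon, which should give the β,γ-unsaturated δ-hydroxy ketone with the carbinol configuration untouched; at −90 °C the cyclopropyl ketone itself is not reduced.

Step 6
Reactants: 8 rac-(1S,6R,7R)-6-hydroxy-4,7-dimethylbicyclo[5.1.0]oct-4-en-2-one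
Product: 9 (1S,6R,7R)-4,7-dimethyl-6-[(3-methylbutanoyl)oxy]bicyclo[5.1.0]oct-4-en-2-one
Conditions: immobilised Burkholderia cepacia lipase, (iPrCH2CO)2O (0.6 equiv), MTBE, 30 °C, stopped near half conversion
Reagents that add atoms: 3-methylbutanoic anhydride, CC(C)CC(=O)OC(=O)CC(C)C
Why: Lipase-catalysed kinetic resolution, in which the empirical size rule for lipases (large group the quaternary cyclopropane carbon, medium group the alkene CH) predicts acylation of the (6R) alcohol, so the step installs the 3-methylbutanoate of the target and sets the absolute configuration while the (6S) alcohol stays behind.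

Step 7
Reactants: 10 3-methylbutan-2-one
Product: 11 trimethyl[(3-methylbut-1-en-2-yl)oxy]silane
Conditions: LiN(iPr)2, THF, −78 °C; TMSCl
Reagents that add atoms: chlorotrimethylsilane, C[Si](C)(C)Cl
Why: Kinetic deprotonation at the methyl group and O-silylation give the less substituted silyl enol ether.

Step 8
Reactants: 9 (1S,6R,7R)-4,7-dimethyl-6-[(3-methylbutanoyl)oxy]bicyclo[5.1.0]oct-4-en-2-one; 11 trimethyl[(3-methylbut-1-en-2-yl)oxy]silane
Product: 13 (3S,3aR,8R,8aR)-3-hydroxy-6,8a-dimethyl-4-oxo-3-(propan-2-yl)-1,2,3,3a,4,5,8,8a-octahydroazulen-8-yl 3-methylbutanoate, via tertiary trimethylsilyl ether 12 (not isolated)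
Conditions: SmI2 (20 mol %), Sm powder (20 mol %), 11 (10 equiv), THF, 60 °C; then citric acid, MeOH–H2O, 0 °C
Reagents that add atoms: none
Why: Proposed new method: electron transfer from SmI2 to the C4 ketone of 9 gives a ketyl that opens the cyclopropane at the exocyclic C1–C3a bond to a primary C1 radical and a samarium enolate at C3a–C4, the radical adds to the CH2 end of 11, and the tertiary α-silyloxy radical (or the silyloxocarbenium ion formed from it by electron transfer to trivalent samarium) closes onto the enolate carbon, after which the new ketyl returns its electron so that the metal turns over. The closest known reaction type is the SmI2-catalysed radical-relay formal [3+2] cycloaddition of alkyl cyclopropyl ketones with alkynes and activated alkenes; a silyl enol ether has not served as the two-carbon partner, and its slow radical addition is met by a large excess of 11, which is tolerable because the open radical recloses reversibly. The five-membered ring closes in the 5-exo-trig mode. C3a is controlled by the tether: the C1–C2–C3 chain hangs from C8a on the face of the former cyclopropane and can reach C3a only from that face, so the ring fusion must be cis with the methyl group and H-3a on the other face. C3 is controlled in the chair-like transition state of a 5-hexenyl-type closure, with the larger isopropyl group pseudo-equatorial (cis to C4) and the C–O bond turned away from the enolate oxygen, which a silyl ether oxygen binds poorly, so the oxygen should end cis to H-3a. The step needs cleavage of the exocyclic rather than the ring-fusion cyclopropane bond and attack at the terminal alkene carbon; overlap of the exocyclic bond with the ketyl orbital in the bicyclo[5.1.0] ketone and the 1,1-disubstitution of 11 secure both, the ester and the trisubstituted alkene are inert to catalytic SmI2, and the acidic work-up frees the tertiary alcohol.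

Step 9
Reactants: 13 (3S,3aR,8R,8aR)-3-hydroxy-6,8a-dimethyl-4-oxo-3-(propan-2-yl)-1,2,3,3a,4,5,8,8a-octahydroazulen-8-yl 3-methylbutanoate
Product: 14 (3S,3aS,4R,8R,8aR)-3,4-dihydroxy-6,8a-dimethyl-3-(propan-2-yl)-1,2,3,3a,4,5,8,8a-octahydroazulen-8-yl 3-methylbutanoate
Conditions: Me4NBH(OAc)3, MeCN–AcOH, −30 °C
Reagents that add atoms: none
Why: Evans–Saksena reduction, in which the C3 hydroxyl binds boron and hydride is delivered within the complex to the face of the C4 ketone that carries this hydroxyl and H-3a (also the open face, since the cis isopropyl group screens the other), so the new hydroxyl should end trans to H-3a; esters are not reduced.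

Step 10
Reactants: 14 (3S,3aS,4R,8R,8aR)-3,4-dihydroxy-6,8a-dimethyl-3-(propan-2-yl)-1,2,3,3a,4,5,8,8a-octahydroazulen-8-yl 3-methylbutanoate; 15 4-[(tert-butyldimethylsilyl)oxy]benzoic acid
Product: 16 (3S,3aS,4R,8R,8aR)-3-hydroxy-6,8a-dimethyl-8-[(3-methylbutanoyl)oxy]-3-(propan-2-yl)-1,2,3,3a,4,5,8,8a-octahydroazulen-4-yl 4-[(tert-butyldimethylsilyl)oxy]benzoate
Conditions: iPrN=C=NiPr, DMAP, CH2Cl2, rt
Reagents that add atoms: none
Why: Steglich esterification acylates the secondary C4 hydroxyl, while the tertiary C3 hydroxyl is too hindered to react and the phenol is masked as its silyl ether.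

Step 11
Reactants: 16 (3S,3aS,4R,8R,8aR)-3-hydroxy-6,8a-dimethyl-8-[(3-methylbutanoyl)oxy]-3-(propan-2-yl)-1,2,3,3a,4,5,8,8a-octahydroazulen-4-yl 4-[(tert-butyldimethylsilyl)oxy]benzoate
Product: 17 (3S,3aS,4R,8R,8aR)-3-hydroxy-6,8a-dimethyl-8-[(3-methylbutanoyl)oxy]-3-(propan-2-yl)-1,2,3,3a,4,5,8,8a-octahydroazulen-4-yl 4-hydroxybenzoate (CNP0086724.1)
Conditions: Bu4NF, AcOH, THF, 0 °C
Reagents that add atoms: none
Why: Fluoride cleaves the aryl silyl ether, and acetic acid buffers the phenoxide so that neither ester should be hydrolysed or migrate.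

Compound list
1 | 2,5-dimethylfuran | Cc1ccc(C)o1 | starting material
2 | 1,1,3,3-tetrabromoacetone | BrC(Br)C(=O)C(Br)Br | starting material
3 | 2,4-dibromo-1,5-dimethyl-8-oxabicyclo[3.2.1]oct-6-en-3-one (bromine epimers) | C[C@]12C(Br)C(=O)C(Br)[C@](C)(O1)C=C2 | intermediate
4 | (1R,5S)-1,5-dimethyl-8-oxabicyclo[3.2.1]oct-6-en-3-one (meso) | C[C@]12CC(=O)C[C@](C)(O1)C=C2 | intermediate
5 | 3,6-dimethylcyclohepta-2,4,6-trien-1-one | CC1=CC(=O)C=C(C)C=C1 | intermediate
6 | rac-(1S,7S)-4,7-dimethylbicyclo[5.1.0]octa-3,5-dien-2-one (one enantiomer drawn) | CC1=CC(=O)[C@H]2C[C@@]2(C)C=C1 | intermediate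
7 | rac-(1S,5R,6S,7R)-5,6-epoxy-4,7-dimethylbicyclo[5.1.0]oct-3-en-2-one (one enantiomer drawn) | CC1=CC(=O)[C@H]2C[C@@]2(C)[C@@H]3O[C@@H]31 | intermediate
8 | rac-(1S,6R,7R)-6-hydroxy-4,7-dimethylbicyclo[5.1.0]oct-4-en-2-one (one enantiomer drawn) | CC1=C[C@@H](O)[C@]2(C)C[C@@H]2C(=O)C1 | intermediate
9 | (1S,6R,7R)-4,7-dimethyl-6-[(3-methylbutanoyl)oxy]bicyclo[5.1.0]oct-4-en-2-one | CC1=C[C@@H](OC(=O)CC(C)C)[C@]2(C)C[C@@H]2C(=O)C1 | intermediate
10 | 3-methylbutan-2-one | CC(C)C(C)=O | starting material
11 | trimethyl[(3-methylbut-1-en-2-yl)oxy]silane | CC(C)C(=C)O[Si](C)(C)C | intermediate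
12 | (3S,3aR,8R,8aR)-6,8a-dimethyl-4-oxo-3-(propan-2-yl)-3-[(trimethylsilyl)oxy]-1,2,3,3a,4,5,8,8a-octahydroazulen-8-yl 3-methylbutanoate | CC1=C[C@@H](OC(=O)CC(C)C)[C@]2(C)CC[C@](O[Si](C)(C)C)(C(C)C)[C@@H]2C(=O)C1 | intermediate
13 | (3S,3aR,8R,8aR)-3-hydroxy-6,8a-dimethyl-4-oxo-3-(propan-2-yl)-1,2,3,3a,4,5,8,8a-octahydroazulen-8-yl 3-methylbutanoate | CC1=C[C@@H](OC(=O)CC(C)C)[C@]2(C)CC[C@](O)(C(C)C)[C@@H]2C(=O)C1 | intermediate
14 | (3S,3aS,4R,8R,8aR)-3,4-dihydroxy-6,8a-dimethyl-3-(propan-2-yl)-1,2,3,3a,4,5,8,8a-octahydroazulen-8-yl 3-methylbutanoate | CC1=C[C@@H](OC(=O)CC(C)C)[C@]2(C)CC[C@](O)(C(C)C)[C@@H]2[C@H](O)C1 | intermediate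
15 | 4-[(tert-butyldimethylsilyl)oxy]benzoic acid | CC(C)(C)[Si](C)(C)Oc1ccc(cc1)C(=O)O | starting material
16 | (3S,3aS,4R,8R,8aR)-3-hydroxy-6,8a-dimethyl-8-[(3-methylbutanoyl)oxy]-3-(propan-2-yl)-1,2,3,3a,4,5,8,8a-octahydroazulen-4-yl 4-[(tert-butyldimethylsilyl)oxy]benzoate | CC1=C[C@@H](OC(=O)CC(C)C)[C@]2(C)CC[C@](O)(C(C)C)[C@@H]2[C@H](OC(=O)c2ccc(O[Si](C)(C)C(C)(C)C)cc2)C1 | intermediate
17 | (3S,3aS,4R,8R,8aR)-3-hydroxy-6,8a-dimethyl-8-[(3-methylbutanoyl)oxy]-3-(propan-2-yl)-1,2,3,3a,4,5,8,8a-octahydroazulen-4-yl 4-hydroxybenzoate | CC1=C[C@@H](OC(=O)CC(C)C)[C@]2(C)CC[C@](O)(C(C)C)[C@@H]2[C@H](OC(=O)c2ccc(O)cc2)C1 | target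

Total step count: 11. Longest linear sequence: 10 steps (steps 1–6 and 8–11); step 7 makes the two-carbon partner.

Steps most likely to fail

1. Step 8 (proposed new method). Addition of the nucleophilic primary radical to the electron-rich enol ether may be too slow, so that reclosure, over-reduction of the radical, or proton transfer to the enolate with loss of the allylic ester takes over. The carbinol centre may also form with poor facial control. The fallback sets out from 9 and uses known chemistry. The SmI2-catalysed formal [3+2] coupling (SmI2, Sm powder, THF, 60 °C) is run with 3-methylbut-1-yne, a partner class for which the relay is established, and should give the cyclopentene (3aS,8R,8aR)-6,8a-dimethyl-4-oxo-3-(propan-2-yl)-1,3a,4,5,8,8a-hexahydroazulen-8-yl 3-methylbutanoate F1. Mukaiyama hydration (Co(acac)2, PhSiH3, O2, iPrOH) of the more accessible cyclopentene double bond, with oxygen entering from the convex face, then gives 13, where the route is rejoined.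

2. Step 6. The enzyme may not accept a carbinol next to a quaternary carbon, or may discriminate the enantiomers poorly. The fallback sets out from 8: the enantiomers are separated by preparative chromatography on a chiral stationary phase (amylose tris(3,5-dimethylphenylcarbamate)). The wanted (1S,6R,7R)-6-hydroxy-4,7-dimethylbicyclo[5.1.0]oct-4-en-2-one F2 is then acylated with 3-methylbutanoyl chloride, pyridine and DMAP in CH2Cl2 to give 9.

3. Step 4. Epoxidation may also attack the enone double bond or the wrong face, and the cyclopropylcarbinyl epoxide may rearrange under traces of acid. The fallback sets out from 6: copper-catalysed 1,6-conjugate borylation (B2pin2, CuCl, PPh3, NaOtBu, MeOH, THF) should deliver boron to the dienone terminus anti to the cyclopropane methylene. After α-protonation this gives rac-4,7-dimethyl-6-(4,4,5,5-tetramethyl-1,3,2-dioxaborolan-2-yl)bicyclo[5.1.0]oct-4-en-2-one F3. Oxidation with NaBO3 in THF–water, with retention, gives 8, so that step 5 is bypassed as well.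

Further compounds
F1 | step 8 | (3aS,8R,8aR)-6,8a-dimethyl-4-oxo-3-(propan-2-yl)-1,3a,4,5,8,8a-hexahydroazulen-8-yl 3-methylbutanoate | CC1=C[C@@H](OC(=O)CC(C)C)[C@]2(C)CC=C(C(C)C)[C@@H]2C(=O)C1
F2 | step 6 | (1S,6R,7R)-6-hydroxy-4,7-dimethylbicyclo[5.1.0]oct-4-en-2-one | CC1=C[C@@H](O)[C@]2(C)C[C@@H]2C(=O)C1
F3 | step 4 | rac-4,7-dimethyl-6-(4,4,5,5-tetramethyl-1,3,2-dioxaborolan-2-yl)bicyclo[5.1.0]oct-4-en-2-one (boron anti to the cyclopropane CH2, one enantiomer drawn) | CC1=C[C@@H](B2OC(C)(C)C(C)(C)O2)[C@]3(C)C[C@@H]3C(=O)C1
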